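**Retrosynthetic overview**
1. Target ⇒ removal of six O-benzyl ethers and one O-silyl ether from a fully protected ester.
2. Ester C–O bond ⇒ tetra-O-benzyl-(+)-catechin (free 3-OH) plus a (3S)-3-silyloxy-5-arylpentanoic acid.
3. Side-chain carbinol ⇒ β-keto ester (asymmetric hydrogenation). Key C–C bond, C2–C3 of the side chain ⇒ decarboxylative Claisen condensation of an arylpropanoyl imidazolide with a malonate half-ester.
4. Building blocks ⇒ dihydrocaffeic acid, potassium ethyl malonate, (+)-catechin, benzyl bromide.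
5. No ring is constructed: rings A, C and B of the flavan, with both flavan stereocentres, come intact from (+)-catechin.

Assumption: the SMILES is taken as drawn, i.e. a (2R,3S) flavan-3-ol (2,3-trans, the (+)-catechin configuration) esterified at O3 with (3S)-5-(3,4-dihydroxyphenyl)-3-hydroxypentanoic acid.

**Route**

Step 1
Reactants: 1 (+)-catechin, (2R,3S)-2-(3,4-dihydroxyphenyl)chromane-3,5,7-triol
Product: 2 5,7,3',4'-tetra-O-benzyl-(+)-catechin, (2R,3S)-5,7-bis(benzyloxy)-2-[3,4-bis(benzyloxy)phenyl]chroman-3-ol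
Conditions: BnBr (4.4 equiv), K2CO3 (5 equiv), DMF, 0 °C → rt, Ar, 36 h
Reagents that add atoms: benzyl bromide, BrCc1ccccc1
Why: Williamson ether synthesis in which K2CO3 deprotonates only the four phenols, so the aliphatic 3-OH stays free and both stereocentres are carried over unchanged from 1.

Step 2
Reactants: 3 3-(3,4-dihydroxyphenyl)propanoic acid (dihydrocaffeic acid)
Product: 4 benzyl 3-[3,4-bis(benzyloxy)phenyl]propanoate
Conditions: BnBr (3.5 equiv), K2CO3 (4.5 equiv), DMF, 60 °C, 12 h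
Reagents that add atoms: benzyl bromide, BrCc1ccccc1
Why: Exhaustive Williamson O-alkylation of both phenols and the carboxylate gives one well-defined, chromatographable compound.

Step 3
Reactants: 4 benzyl 3-[3,4-bis(benzyloxy)phenyl]propanoate
Product: 5 3-[3,4-bis(benzyloxy)phenyl]propanoic acid
Conditions: LiOH·H2O (3 equiv), THF/MeOH/H2O 3:1:1, 40 °C; then 1 M HCl
Reagents that add atoms: lithium hydroxide, [Li+].[OH-]
Why: Saponification cleaves only the ester, because aryl benzyl ethers are inert to aqueous hydroxide.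

Step 4
Reactants: 5 3-[3,4-bis(benzyloxy)phenyl]propanoic acid; 6 potassium ethyl malonate (potassium 3-ethoxy-3-oxopropanoate)
Product: 10 ethyl 5-[3,4-bis(benzyloxy)phenyl]-3-oxopentanoate, via acyl imidazolide 7 (not isolated), via magnesium ethyl malonate 8 (not isolated), via acylmalonic half-ester 9 (not isolated)
Conditions: 5, 1,1'-carbonyldiimidazole (1.2 equiv), THF, rt, 2 h; separately 6 (2 equiv), MgCl2 (2.2 equiv), Et3N (3 equiv), MeCN, rt, 3 h; combine, rt → 45 °C, 16 h; 1 M HCl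
Reagents that add atoms: none
Why: Masamune–Brooks decarboxylative crossed Claisen condensation, in which the magnesium-chelated malonate half-ester is C-acylated by the acyl imidazolide and the adduct loses CO2 on acidification, so self-condensation and double acylation are excluded.

Step 5
Reactants: 10 ethyl 5-[3,4-bis(benzyloxy)phenyl]-3-oxopentanoate
Product: 11 ethyl (3S)-5-[3,4-bis(benzyloxy)phenyl]-3-hydroxypentanoate
Conditions: H2 (10 atm), RuCl2[(S)-BINAP](DMF)n (1 mol %, from [RuCl2(benzene)]2 and (S)-BINAP), EtOH, 60 °C, 24 h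
Reagents that add atoms: none
Why: Noyori asymmetric hydrogenation of a chelating β-keto ester, where the (S)-BINAP ligand directs hydride to one ketone face and sets the (3S) carbinol (same sense as (R)-BINAP giving (R)-3-hydroxybutanoate, typically ≥97% ee), and the homogeneous ruthenium catalyst leaves aryl benzyl ethers untouched.

Step 6
Reactants: 11 ethyl (3S)-5-[3,4-bis(benzyloxy)phenyl]-3-hydroxypentanoate
Product: 12 ethyl (3S)-5-[3,4-bis(benzyloxy)phenyl]-3-[(tert-butyldimethylsilyl)oxy]pentanoate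
Conditions: TBSCl (1.5 equiv), imidazole (3 equiv), DMF, rt, 12 h
Reagents that add atoms: tert-butyldimethylsilyl chloride, CC(C)(C)[Si](C)(C)Cl
Why: Imidazole-promoted O-silylation masks the carbinol so the acid cannot acylate itself in step 8, and the stereocentre is not touched.

Step 7
Reactants: 12 ethyl (3S)-5-[3,4-bis(benzyloxy)phenyl]-3-[(tert-butyldimethylsilyl)oxy]pentanoate
Product: 13 (3S)-5-[3,4-bis(benzyloxy)phenyl]-3-[(tert-butyldimethylsilyl)oxy]pentanoic acid
Conditions: LiOH·H2O (3 equiv), THF/MeOH/H2O 3:1:1, 0 °C → rt; then cold 1 M HCl to pH 4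
Reagents that add atoms: lithium hydroxide, [Li+].[OH-]
Why: Saponification of the ethyl ester is tolerated by the secondary silyl ether and the benzyl ethers, and C3 is not α to the carbonyl so it cannot epimerise.

Step 8
Reactants: 13 (3S)-5-[3,4-bis(benzyloxy)phenyl]-3-[(tert-butyldimethylsilyl)oxy]pentanoic acid (1.3 equiv); 2 5,7,3',4'-tetra-O-benzyl-(+)-catechin
Product: 14 (2R,3S)-5,7-bis(benzyloxy)-2-[3,4-bis(benzyloxy)phenyl]chroman-3-yl (3S)-5-[3,4-bis(benzyloxy)phenyl]-3-[(tert-butyldimethylsilyl)oxy]pentanoate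
Conditions: DCC (1.5 equiv), DMAP (0.3 equiv), CH2Cl2, 0 °C → rt, 24 h
Reagents that add atoms: none
Why: Steglich esterification (carbodiimide activation with DMAP acyl transfer) is the standard acylation of the hindered 3-OH of benzylated flavan-3-ols and proceeds with retention at every stereocentre because only the O–H bond reacts.

Step 9
Reactants: 14 the silyl-protected hexabenzyl ester
Product: 15 (2R,3S)-5,7-bis(benzyloxy)-2-[3,4-bis(benzyloxy)phenyl]chroman-3-yl (3S)-5-[3,4-bis(benzyloxy)phenyl]-3-hydroxypentanoate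
Conditions: HF·pyridine, pyridine, THF, 0 °C → rt, 12 h
Reagents that add atoms: none
Why: Fluoride-mediated desilylation under buffered, non-basic conditions frees the β-hydroxy ester without elimination, retro-aldol cleavage or acyl transfer, and benzyl ethers are inert.

Step 10
Reactants: 15 the hexabenzyl β-hydroxy ester
Product: 16 phylloflavan, (2R,3S)-2-(3,4-dihydroxyphenyl)-5,7-dihydroxychroman-3-yl (3S)-5-(3,4-dihydroxyphenyl)-3-hydroxypentanoate
Conditions: H2 (1 atm), Pd(OH)2/C (20 wt %), THF/MeOH 1:1, rt, 6–12 h; filter, Sephadex LH-20 (MeOH)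
Reagents that add atoms: none
Why: Catalytic hydrogenolysis removes the six aryl benzyl ethers much faster than it attacks the ring C benzylic C2–O bond or the ester, so all three stereocentres survive.

**Compound list**
1 | (+)-catechin, (2R,3S)-2-(3,4-dihydroxyphenyl)chromane-3,5,7-triol | O[C@H]1Cc2c(O)cc(O)cc2O[C@@H]1c1ccc(O)c(O)c1 | starting material
2 | 5,7,3',4'-tetra-O-benzyl-(+)-catechin, (2R,3S)-5,7-bis(benzyloxy)-2-[3,4-bis(benzyloxy)phenyl]chroman-3-ol | O[C@H]1Cc2c(OCc3ccccc3)cc(OCc3ccccc3)cc2O[C@@H]1c1ccc(OCc2ccccc2)c(OCc2ccccc2)c1 | intermediate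
3 | 3-(3,4-dihydroxyphenyl)propanoic acid | OC(=O)CCc1ccc(O)c(O)c1 | starting material
4 | benzyl 3-[3,4-bis(benzyloxy)phenyl]propanoate | O=C(CCc1ccc(OCc2ccccc2)c(OCc2ccccc2)c1)OCc1ccccc1 | intermediate
5 | 3-[3,4-bis(benzyloxy)phenyl]propanoic acid | OC(=O)CCc1ccc(OCc2ccccc2)c(OCc2ccccc2)c1 | intermediate
6 | potassium ethyl malonate | CCOC(=O)CC(=O)[O-].[K+] | starting material
7 | 1-{3-[3,4-bis(benzyloxy)phenyl]propanoyl}imidazole (acyl imidazolide) | O=C(CCc1ccc(OCc2ccccc2)c(OCc2ccccc2)c1)n1ccnc1 | intermediate (not isolated)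
8 | magnesium ethyl malonate (magnesium chelate of the doubly deprotonated half-ester) | CCOC(=O)[CH-]C(=O)[O-].[Mg+2] | intermediate (not isolated)
9 | 5-[3,4-bis(benzyloxy)phenyl]-2-(ethoxycarbonyl)-3-oxopentanoic acid (acylmalonic half-ester, held as its magnesium chelate until the acid quench) | CCOC(=O)C(C(=O)O)C(=O)CCc1ccc(OCc2ccccc2)c(OCc2ccccc2)c1 | intermediate (not isolated)
10 | ethyl 5-[3,4-bis(benzyloxy)phenyl]-3-oxopentanoate | CCOC(=O)CC(=O)CCc1ccc(OCc2ccccc2)c(OCc2ccccc2)c1 | intermediate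
11 | ethyl (3S)-5-[3,4-bis(benzyloxy)phenyl]-3-hydroxypentanoate | CCOC(=O)C[C@@H](O)CCc1ccc(OCc2ccccc2)c(OCc2ccccc2)c1 | intermediate
12 | ethyl (3S)-5-[3,4-bis(benzyloxy)phenyl]-3-[(tert-butyldimethylsilyl)oxy]pentanoate | CCOC(=O)C[C@@H](O[Si](C)(C)C(C)(C)C)CCc1ccc(OCc2ccccc2)c(OCc2ccccc2)c1 | intermediate
13 | (3S)-5-[3,4-bis(benzyloxy)phenyl]-3-[(tert-butyldimethylsilyl)oxy]pentanoic acid | OC(=O)C[C@@H](O[Si](C)(C)C(C)(C)C)CCc1ccc(OCc2ccccc2)c(OCc2ccccc2)c1 | intermediate
14 | (2R,3S)-5,7-bis(benzyloxy)-2-[3,4-bis(benzyloxy)phenyl]chroman-3-yl (3S)-5-[3,4-bis(benzyloxy)phenyl]-3-[(tert-butyldimethylsilyl)oxy]pentanoate | O=C(C[C@@H](O[Si](C)(C)C(C)(C)C)CCc1ccc(OCc2ccccc2)c(OCc2ccccc2)c1)O[C@H]1Cc2c(OCc3ccccc3)cc(OCc3ccccc3)cc2O[C@@H]1c1ccc(OCc2ccccc2)c(OCc2ccccc2)c1 | intermediate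
15 | (2R,3S)-5,7-bis(benzyloxy)-2-[3,4-bis(benzyloxy)phenyl]chroman-3-yl (3S)-5-[3,4-bis(benzyloxy)phenyl]-3-hydroxypentanoate | O=C(C[C@@H](O)CCc1ccc(OCc2ccccc2)c(OCc2ccccc2)c1)O[C@H]1Cc2c(OCc3ccccc3)cc(OCc3ccccc3)cc2O[C@@H]1c1ccc(OCc2ccccc2)c(OCc2ccccc2)c1 | intermediate
16 | phylloflavan, (2R,3S)-2-(3,4-dihydroxyphenyl)-5,7-dihydroxychroman-3-yl (3S)-5-(3,4-dihydroxyphenyl)-3-hydroxypentanoate | O=C(C[C@@H](O)CCc1ccc(O)c(O)c1)O[C@H]1Cc2c(O)cc(O)cc2O[C@@H]1c1ccc(O)c(O)c1 | target

**Step count and risk**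

Total steps: 10. Longest linear sequence: 9 steps (steps 2 to 10, from 3); step 1 is the convergent branch.

The three steps most likely to fail:

Step 1. The risks are C-benzylation of the electron-rich ring A, some base-induced C2 epimerisation and a moderate yield. The fallback sets out from 1 and comes back at 2. Compound 1 is peracetylated (Ac2O, pyridine) to (+)-catechin pentaacetate F1. F1 is treated with BnBr and K2CO3 in DMF containing about 5 equiv of MeOH, so each aryl acetate is methanolysed slowly and its phenoxide is trapped at oxygen as it forms. This gives 3-O-acetyl-5,7,3',4'-tetra-O-benzyl-(+)-catechin F2, because the aliphatic acetate reacts far more slowly and the 3-OH cannot be benzylated by K2CO3 in any case. K2CO3 in MeOH/THF then removes the 3-acetate and gives 2.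

Step 5. The hydrogenation needs a pressure vessel and an oxygen-free, well-formed catalyst, and a poor batch gives low conversion or low ee. The fallback sets the carbinol by asymmetric carbonyl allylation; it sets out from 4 and comes back at 13. i-Bu2AlH (toluene, −78 °C) reduces 4 to 3-[3,4-bis(benzyloxy)phenyl]propanal F3. Brown allylation with (+)-Ipc2B(allyl) (from (+)-Ipc2BOMe and allylmagnesium bromide, Et2O, −78 °C, then NaOH/H2O2) gives (3S)-1-[3,4-bis(benzyloxy)phenyl]hex-5-en-3-ol F4; the (+)-reagent gives the (S) homoallylic alcohol from unbranched aldehydes, in about 90–95% ee. TBSCl and imidazole give tert-butyl{[(3S)-1-[3,4-bis(benzyloxy)phenyl]hex-5-en-3-yl]oxy}dimethylsilane F5. Lemieux–Johnson cleavage (catalytic OsO4, NaIO4, 2,6-lutidine, dioxane/H2O) gives (3S)-5-[3,4-bis(benzyloxy)phenyl]-3-[(tert-butyldimethylsilyl)oxy]pentanal F6. Pinnick oxidation (NaClO2, NaH2PO4, 2-methyl-2-butene, t-BuOH/H2O) gives 13.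

Step 8. The alcohol is a hindered secondary one, and N-acylurea formation or β-elimination of the activated silyloxy acid would cut the yield. The fallback forms the ester by acylketene trapping and sets the carbinol afterwards; it sets out from 5 (with 2) and comes back at 15. Compound 5, Meldrum's acid, DCC and DMAP (CH2Cl2) give 5-{3-[3,4-bis(benzyloxy)phenyl]propanoyl}-2,2-dimethyl-1,3-dioxane-4,6-dione F7. Heating F7 with 2 in toluene at 90–110 °C releases the acylketene, which the 3-OH of 2 captures to give (2R,3S)-5,7-bis(benzyloxy)-2-[3,4-bis(benzyloxy)phenyl]chroman-3-yl 5-[3,4-bis(benzyloxy)phenyl]-3-oxopentanoate F8. Catalyst-controlled hydrogenation of F8 with RuCl2[(S)-BINAP](DMF)n (H2, CH2Cl2/EtOH) gives 15 directly, with no silyl ether needed.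

**Further compounds**
F1 | step 1 | (+)-catechin pentaacetate | CC(=O)O[C@H]1Cc2c(OC(C)=O)cc(OC(C)=O)cc2O[C@@H]1c1ccc(OC(C)=O)c(OC(C)=O)c1
F2 | step 1 | 3-O-acetyl-5,7,3',4'-tetra-O-benzyl-(+)-catechin | CC(=O)O[C@H]1Cc2c(OCc3ccccc3)cc(OCc3ccccc3)cc2O[C@@H]1c1ccc(OCc2ccccc2)c(OCc2ccccc2)c1
F3 | step 5 | 3-[3,4-bis(benzyloxy)phenyl]propanal | O=CCCc1ccc(OCc2ccccc2)c(OCc2ccccc2)c1
F4 | step 5 | (3S)-1-[3,4-bis(benzyloxy)phenyl]hex-5-en-3-ol | C=CC[C@@H](O)CCc1ccc(OCc2ccccc2)c(OCc2ccccc2)c1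
F5 | step 5 | tert-butyl{[(3S)-1-[3,4-bis(benzyloxy)phenyl]hex-5-en-3-yl]oxy}dimethylsilane | C=CC[C@@H](O[Si](C)(C)C(C)(C)C)CCc1ccc(OCc2ccccc2)c(OCc2ccccc2)c1
F6 | step 5 | (3S)-5-[3,4-bis(benzyloxy)phenyl]-3-[(tert-butyldimethylsilyl)oxy]pentanal | O=CC[C@@H](O[Si](C)(C)C(C)(C)C)CCc1ccc(OCc2ccccc2)c(OCc2ccccc2)c1
F7 | step 8 | 5-{3-[3,4-bis(benzyloxy)phenyl]propanoyl}-2,2-dimethyl-1,3-dioxane-4,6-dione | CC1(C)OC(=O)C(C(=O)CCc2ccc(OCc3ccccc3)c(OCc3ccccc3)c2)C(=O)O1
F8 | step 8 | (2R,3S)-5,7-bis(benzyloxy)-2-[3,4-bis(benzyloxy)phenyl]chroman-3-yl 5-[3,4-bis(benzyloxy)phenyl]-3-oxopentanoate | O=C(CC(=O)CCc1ccc(OCc2ccccc2)c(OCc2ccccc2)c1)O[C@H]1Cc2c(OCc3ccccc3)cc(OCc3ccccc3)cc2O[C@@H]1c1ccc(OCc2ccccc2)c(OCc2ccccc2)c1
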